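**Retrosynthetic overview**

- Chain numbering used below: C1 is the lactone C=O, C15 is the CH2 on the furan; the target is then 4S,5R,10R with 8E and 12E.
- The carbinol carbon C10 is cut on both sides and brought in as bis(pinacolatoboryl)methane, a nucleophilic, polarity-reversed equivalent of a carbinol (reduced acyl) dianion. C10–C11 is made by alkylation with an allylic bromide. C9–C10 is made last, by an enantiotopic-group-selective cross-coupling with an alkenyl bromide, and C–B is then oxidised to C–OH.
- West allylic bromide (C11–C15 plus furan): furan-3-ylmethanol and isoprene monoxide, joined by copper-catalysed SN2′ opening.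
- East alkenyl bromide (C1–C9): pent-4-yn-1-ol, then carboalumination (E-C8=C9), Johnson–Claisen (E-C4=C5), Shi epoxidation and lactonisation (C4 and C5).
- Rings: the furan is bought. The γ-lactone is the only ring made (step 9); it opens under the coupling base and is reclosed in the last operation.

Assumption: the antipode of the TADDOL-derived phosphoramidite used in step 10 is the one that delivers the 10R boronate; its sense of induction is taken from the published simple cases and would be confirmed on a model bromide.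

**Step 1**
Reactants: 1 furan-3-ylmethanol
Product: 2 3-(chloromethyl)furan
Conditions: SOCl2, pyridine, Et2O, 0 °C
Reagents that add atoms: thionyl chloride, O=S(Cl)Cl
Why: Deoxychlorination of a primary furylmethyl alcohol through its chlorosulfite, with pyridine trapping HCl so the acid-sensitive furan survives; no stereocentre is involved.

**Step 2**
Reactants: 2 3-(chloromethyl)furan; 3 2-methyl-2-vinyloxirane (isoprene monoxide, racemic)
Product: 5 (2E)-5-(furan-3-yl)-2-methylpent-2-en-1-ol, via furan-3-ylmethylmagnesium chloride 4 (not isolated)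
Conditions: Mg, THF, 0 °C; then CuI (10 mol %), 3, THF, −40 → 0 °C; aq. NH4Cl
Reagents that add atoms: none
Why: Copper-catalysed SN2′ opening of a vinyl oxirane by a Grignard reagent joins the furylmethyl carbon to the vinyl terminus and gives the E-trisubstituted allylic alcohol (E:Z expected about 9:1, minor isomer removed on AgNO3-doped silica).

**Step 3**
Reactants: 5 (2E)-5-(furan-3-yl)-2-methylpent-2-en-1-ol
Product: 6 3-[(3E)-5-bromo-4-methylpent-3-en-1-yl]furan
Conditions: PBr3 (0.4 equiv), pyridine (cat.), Et2O, −10 °C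
Reagents that add atoms: phosphorus tribromide, BrP(Br)Br
Why: SN2 bromination of the primary allylic alcohol through its phosphite ester at low temperature keeps the olefin position and E geometry; the bromide is used crude at once.

**Step 4**
Reactants: 7 2,2'-methylenebis(4,4,5,5-tetramethyl-1,3,2-dioxaborolane); 6 3-[(3E)-5-bromo-4-methylpent-3-en-1-yl]furan
Product: 9 2,2'-[(3E)-6-(furan-3-yl)-3-methylhex-3-ene-1,1-diyl]bis(4,4,5,5-tetramethyl-1,3,2-dioxaborolane), via bis(pinacolatoboryl)methyllithium 8 (not isolated)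
Conditions: lithium 2,2,6,6-tetramethylpiperidide (LiTMP), THF, 0 °C; then 6, 0 °C → rt
Reagents that add atoms: none
Why: Deprotonation of the doubly boron-stabilised CH2 gives an α,α-diboryl carbanion, a nucleophilic stand-in for the future carbinol carbon C10, which is alkylated SN2 at the CH2Br terminus of the allylic bromide (Matteson-type alkylation of bis(boryl)methane), so C10–C11 joins a carbinol carbon to an electrophile.

**Step 5**
Reactants: 10 pent-4-yn-1-ol
Product: 12 (4E)-5-bromo-4-methylpent-4-en-1-ol, via alkenylalane 11 (not isolated)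
Conditions: AlMe3 (3 equiv), Cp2ZrCl2 (0.25 equiv), CH2Cl2, 0 °C → rt; then NBS, THF, −30 → 0 °C; aq. potassium sodium tartrate
Reagents that add atoms: trimethylaluminium, C[Al](C)C; N-bromosuccinimide, O=C1CCC(=O)N1Br
Why: Negishi zirconium-catalysed syn-carboalumination places methyl on the internal and aluminium on the terminal alkyne carbon, and bromodealumination with retention gives the E-bromoalkene (C8=C9).

**Step 6**
Reactants: 12 (4E)-5-bromo-4-methylpent-4-en-1-ol
Product: 13 (4E)-5-bromo-4-methylpent-4-enal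
Conditions: TEMPO (10 mol %), PhI(OAc)2, CH2Cl2, rt
Reagents that add atoms: none
Why: Oxoammonium-mediated oxidation of the primary alcohol stops at the aldehyde and leaves the bromoalkene untouched.

**Step 7**
Reactants: 13 (4E)-5-bromo-4-methylpent-4-enal; 14 isopropenylmagnesium bromide
Product: 15 (6E)-7-bromo-2,6-dimethylhepta-1,6-dien-3-ol (racemic)
Conditions: THF, −78 → 0 °C; aq. NH4Cl
Reagents that add atoms: none
Why: Grignard 1,2-addition to the aldehyde; the new carbinol centre is left racemic on purpose because it is erased in step 8.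

**Step 8**
Reactants: 15 (6E)-7-bromo-2,6-dimethylhepta-1,6-dien-3-ol; 16 triethyl orthoacetate
Product: 18 ethyl (4E,8E)-9-bromo-4,8-dimethylnona-4,8-dienoate, via mixed ketene acetal 17 (not isolated)
Conditions: EtCO2H (cat.), neat 16 (6 equiv), 138 °C, EtOH distilled off
Reagents that add atoms: none
Why: Johnson–Claisen [3,3]-rearrangement through a chair transition state with the side chain equatorial gives the E-trisubstituted γ,δ-unsaturated ester (C4=C5).

**Step 9**
Reactants: 18 ethyl (4E,8E)-9-bromo-4,8-dimethylnona-4,8-dienoate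
Product: 20 (5S)-5-[(1R,4E)-5-bromo-1-hydroxy-4-methylpent-4-en-1-yl]-5-methyloxolan-2-one, via (4R,5R)-epoxy ester 19 (not isolated)
Conditions: D-fructose-derived Shi ketone (30 mol %), Oxone (2KHSO5·KHSO4·K2SO4), K2CO3, Bu4NHSO4, MeCN–(MeO)2CH2–aq. Na2B4O7 buffer, 0 °C; crude epoxide, then CSA (10 mol %), wet CH2Cl2, rt
Reagents that add atoms: potassium peroxymonosulfate, [K+].[O-]S(=O)(=O)OO; water, O
Why: Shi asymmetric epoxidation (chiral dioxirane, spiro transition state) attacks only the electron-rich trialkyl olefin and gives the (4R,5R)-epoxide, and acid-promoted 5-exo attack of the ester carbonyl at the tertiary epoxide carbon with inversion sets C4 as S while C5 keeps R.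

**Step 10**
Reactants: 9 2,2'-[(3E)-6-(furan-3-yl)-3-methylhex-3-ene-1,1-diyl]bis(4,4,5,5-tetramethyl-1,3,2-dioxaborolane) (1.3 equiv); 20 (5S)-5-[(1R,4E)-5-bromo-1-hydroxy-4-methylpent-4-en-1-yl]-5-methyloxolan-2-one
Product: 24 (5S)-5-[(1R,4E,6R,8E)-11-(furan-3-yl)-1,6-dihydroxy-4,8-dimethylundeca-4,8-dien-1-yl]-5-methyloxolan-2-one, via ring-opened potassium carboxylate 21 (not isolated), via allylic boronate 22 (not isolated), via trihydroxy acid 23 (not isolated)
Conditions: Pd(OAc)2 (5 mol %), TADDOL-derived phosphoramidite (10 mol %), 8 M aq. KOH, 1,4-dioxane, rt; then 30% H2O2, 0 °C → rt; Na2S2O3, 1 M HCl to pH 3; PPTS (cat.), CH2Cl2, rt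
Reagents that add atoms: hydrogen peroxide, OO
Why: Enantiotopic-group-selective Suzuki–Miyaura coupling of a geminal bis(boronate) (Morken) lets the chiral palladium complex transmetalate one of the two C–B bonds of the nucleophilic C10 onto the alkenyl bromide with retention of E geometry, stereoretentive oxidation of the remaining C–B bond then gives the 10R carbinol, and the lactone saponified by KOH recloses on acidification.

**Compound list**

1 | furan-3-ylmethanol | OCc1ccoc1 | starting material
2 | 3-(chloromethyl)furan | ClCc1ccoc1 | intermediate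
3 | 2-methyl-2-vinyloxirane (isoprene monoxide, racemic) | CC1(C=C)CO1 | starting material
4 | furan-3-ylmethylmagnesium chloride | Cl[Mg]Cc1ccoc1 | intermediate (not isolated)
5 | (2E)-5-(furan-3-yl)-2-methylpent-2-en-1-ol | OC/C(C)=C/CCc1ccoc1 | intermediate
6 | 3-[(3E)-5-bromo-4-methylpent-3-en-1-yl]furan | BrC/C(C)=C/CCc1ccoc1 | intermediate
7 | 2,2'-methylenebis(4,4,5,5-tetramethyl-1,3,2-dioxaborolane) | CC1(C)OB(CB2OC(C)(C)C(C)(C)O2)OC1(C)C | starting material
8 | [bis(4,4,5,5-tetramethyl-1,3,2-dioxaborolan-2-yl)methyl]lithium | [Li]C(B1OC(C)(C)C(C)(C)O1)B1OC(C)(C)C(C)(C)O1 | intermediate (not isolated)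
9 | 2,2'-[(3E)-6-(furan-3-yl)-3-methylhex-3-ene-1,1-diyl]bis(4,4,5,5-tetramethyl-1,3,2-dioxaborolane) | CC1(C)OB(OC1(C)C)C(C/C(C)=C/CCc1ccoc1)B1OC(C)(C)C(C)(C)O1 | intermediate
10 | pent-4-yn-1-ol | OCCCC#C | starting material
11 | [(1E)-5-(dimethylalumanyloxy)-2-methylpent-1-en-1-yl]dimethylalumane | C[Al](C)OCCC/C(C)=C/[Al](C)C | intermediate (not isolated)
12 | (4E)-5-bromo-4-methylpent-4-en-1-ol | OCCC/C(C)=C/Br | intermediate
13 | (4E)-5-bromo-4-methylpent-4-enal | O=CCC/C(C)=C/Br | intermediate
14 | isopropenylmagnesium bromide (prop-1-en-2-ylmagnesium bromide) | CC(=C)[Mg]Br | starting material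
15 | (6E)-7-bromo-2,6-dimethylhepta-1,6-dien-3-ol (racemic) | C=C(C)C(O)CC/C(C)=C/Br | intermediate
16 | triethyl orthoacetate (1,1,1-triethoxyethane) | CCOC(C)(OCC)OCC | starting material
17 | (6E)-7-bromo-3-[(1-ethoxyethenyl)oxy]-2,6-dimethylhepta-1,6-diene | C=C(OCC)OC(CC/C(C)=C/Br)C(C)=C | intermediate (not isolated)
18 | ethyl (4E,8E)-9-bromo-4,8-dimethylnona-4,8-dienoate | CCOC(=O)CC/C(C)=C/CC/C(C)=C/Br | intermediate
19 | ethyl 3-[(2R,3R)-3-[(3E)-4-bromo-3-methylbut-3-en-1-yl]-2-methyloxiran-2-yl]propanoate | CCOC(=O)CC[C@@]1(C)O[C@@H]1CC/C(C)=C/Br | intermediate (not isolated)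
20 | (5S)-5-[(1R,4E)-5-bromo-1-hydroxy-4-methylpent-4-en-1-yl]-5-methyloxolan-2-one | Br/C=C(\C)CC[C@@H](O)[C@]1(C)CCC(=O)O1 | intermediate
21 | potassium (4S,5R,8E)-9-bromo-4,5-dihydroxy-4,8-dimethylnon-8-enoate | [K+].[O-]C(=O)CC[C@](C)(O)[C@H](O)CC/C(C)=C/Br | intermediate (not isolated)
22 | potassium (4S,5R,8E,10R,12E)-15-(furan-3-yl)-4,5-dihydroxy-4,8,12-trimethyl-10-(4,4,5,5-tetramethyl-1,3,2-dioxaborolan-2-yl)pentadeca-8,12-dienoate | [K+].[O-]C(=O)CC[C@](C)(O)[C@H](O)CC/C(C)=C/[C@H](B1OC(C)(C)C(C)(C)O1)C/C(C)=C/CCc1ccoc1 | intermediate (not isolated)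
23 | (4S,5R,8E,10R,12E)-15-(furan-3-yl)-4,5,10-trihydroxy-4,8,12-trimethylpentadeca-8,12-dienoic acid | OC(=O)CC[C@](C)(O)[C@H](O)CC/C(C)=C/[C@H](O)C/C(C)=C/CCc1ccoc1 | intermediate (not isolated)
24 | (5S)-5-[(1R,4E,6R,8E)-11-(furan-3-yl)-1,6-dihydroxy-4,8-dimethylundeca-4,8-dien-1-yl]-5-methyloxolan-2-one (CNP0121168.3) | C/C(=C\[C@H](O)C/C(C)=C/CCc1ccoc1)CC[C@@H](O)[C@]1(C)CCC(=O)O1 | target

**Step count**

Total: 10 steps. Longest linear sequence: 6 steps (steps 5–10, from pent-4-yn-1-ol). The west branch is steps 1–4 and joins at step 10.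

**Three steps most likely to fail, each with a fallback**

Step 10. The late coupling runs on an unprotected, saponified bromide, and both turnover and the selectivity at C10 (expected roughly 9:1 to 19:1) are uncertain. The fallback sets out from 9 and 20 and comes back at 24. The bis(boronate) 9 is oxidised with NaBO3·4H2O (THF–H2O, 0 °C) to (3E)-6-(furan-3-yl)-3-methylhex-3-enal F1, which is used at once. F1 is coupled with 20 in a Nozaki–Hiyama–Kishi reaction (CrCl2, NiCl2 cat., Kishi-type chiral sulfonamide ligand, Et3N, THF, rt). The alkenylchromium species adds only to the aldehyde, so lactone and hydroxyl need no protection and 24 is formed directly. C10 is then set by ligand-controlled carbonyl addition, not by the boron coupling.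

Step 2. The E:Z ratio of the SN2′ opening and homocoupling of the furylmethyl Grignard reagent are the concerns. The fallback sets out from 2 and comes back at 5. Compound 2 is coupled with allylmagnesium bromide (THF, 0 °C) to 3-(but-3-en-1-yl)furan F2. Cross-metathesis of F2 with methacrolein (second-generation Grubbs catalyst, CH2Cl2, 40 °C) gives (2E)-5-(furan-3-yl)-2-methylpent-2-enal F3, essentially as the E isomer. Luche reduction (NaBH4, CeCl3·7H2O, MeOH, 0 °C) returns 5.

Step 9. The ee of the Shi epoxidation and a clean 5-exo lactonisation of the epoxy ester are the concerns. The fallback sets out from 15 and comes back at 20. Racemic 15 is submitted to Sharpless kinetic-resolution epoxidation (Ti(OiPr)4, D-(−)-diisopropyl tartrate, t-BuOOH 0.6 equiv, 4 Å sieves, CH2Cl2, −20 °C). The R alcohol reacts fast and gives the erythro epoxy alcohol (1R,4E)-5-bromo-4-methyl-1-[(2S)-2-methyloxiran-2-yl]pent-4-en-1-ol F4, with both stereocentres fixed by the tartrate; the maximum yield is 50 %. Dilithioacetate (LiCH2CO2Li from AcOH and LiN(iPr)2, THF, 0 → 45 °C) opens the oxirane at its CH2 terminus. Acidification gives (4S,5R,8E)-9-bromo-4,5-dihydroxy-4,8-dimethylnon-8-enoic acid F5, which lactonises to 20.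

**Further compounds**

F1 | step 10 | (3E)-6-(furan-3-yl)-3-methylhex-3-enal | O=CC/C(C)=C/CCc1ccoc1
F2 | step 2 | 3-(but-3-en-1-yl)furan | C=CCCc1ccoc1
F3 | step 2 | (2E)-5-(furan-3-yl)-2-methylpent-2-enal | O=C/C(C)=C/CCc1ccoc1
F4 | step 9 | (1R,4E)-5-bromo-4-methyl-1-[(2S)-2-methyloxiran-2-yl]pent-4-en-1-ol | Br/C=C(\C)CC[C@@H](O)[C@]1(C)CO1
F5 | step 9 | (4S,5R,8E)-9-bromo-4,5-dihydroxy-4,8-dimethylnon-8-enoic acid | OC(=O)CC[C@](C)(O)[C@H](O)CC/C(C)=C/Br
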